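**Plan**

- Retrosynthesis: the dihydropyran ring is cut first at O–C(Me) and CH2–CH (retro-hetero-Diels–Alder) to (−)-β-caryophyllene and an o-quinone methide. The acyl C–C bond is cut next. The carbocyclic six-membered ring is cut last, at its C(=O)–CMe2 bond (retro-6π) and at the two bonds that join a vinylketene to an ynol ether (retro-[2+2]).
- Enabling feature: the carbocycle is a 6,6-dimethylcyclohexa-2,4-dien-1-one with oxygen on C1, C3 and C5. The C1–C6 bond is the bond a dienylketene 6π closure makes. The three oxygens map onto one ketene C=O and two ynol-ether oxygens. The hydrogen-free C6 stops the annulation before aromatization, so the ring arrives already dearomatized.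
- Forward: dimethylketene and ethoxyacetylene give a cyclobutenone. A cascade with 1-ethoxypropyne expands a four-membered ring by two carbons into the six-membered ring, and acid unmasks the triketone in the same flask. C-Acylation follows. Oxidative o-quinone methide formation and hetero-Diels–Alder reaction close the pyran ring last.
- Stereochemistry: the two cyclobutane ring-fusion centers are bought with (−)-β-caryophyllene. They relay both new centers (C–O quaternary carbon R, ring-fusion CH S) in one cycloaddition: the E alkene gives the trans fusion, and the exposed face of the βα conformer gives the facial sense. The side-chain S center is bought with (S)-2-methylbutanoic acid.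

Key step: step 2

Assumption: the cyclic β-triketones of the route are tautomer mixtures and are drawn in the enol form that matches the target; "(−)-β-caryophyllene" is the natural (1R,9S,4E) enantiomer.

**Step 1**
Reactants: 1 isobutyryl chloride; 2 ethoxyacetylene
Product: 4 3-ethoxy-4,4-dimethylcyclobut-2-en-1-one, via dimethylketene 3 (not isolated)
Conditions: Et3N (1.2 equiv), Et2O, 35 °C
Reagents that add atoms: none
Why: Dehydrochlorination should give dimethylketene, which is taken up in a regioselective ketene–alkyne [2+2] cycloaddition in which the nucleophilic unsubstituted alkyne carbon attacks the ketene carbonyl carbon, so the ethoxy group ends up at C3 next to the gem-dimethyl carbon; no stereocenter is formed.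

**Step 2**
Reactants: 4 3-ethoxy-4,4-dimethylcyclobut-2-en-1-one; 5 1-ethoxyprop-1-yne
Product: 10 3,5-dihydroxy-4,6,6-trimethylcyclohexa-2,4-dien-1-one, via vinylketene 6 (not isolated), via alkenylcyclobutenone 7 (not isolated), via dienylketene 8 (not isolated), via diethoxydienone 9 (not isolated)
Conditions: hν (300 nm), PhMe, 20 °C, ynol ether in threefold excess; then 80 °C, dark; then 2 M HCl (aq), THF, 50 °C
Reagents that add atoms: water (O)
Why: Proposed new method: light opens cyclobutenone 4 by 4π electrocyclic cleavage to vinylketene 6, whose ketene C=C bond adds ynol ether 5 in a polar ketene–alkyne [2+2] cycloaddition (first closure: the four-membered ring of 7, carbonyl carbon to the methyl-bearing alkyne carbon, ketene α-carbon to the ethoxy-bearing one), and on warming 7 opens reversibly to dienylketene 8, which closes by thermal disrotatory 6π electrocyclization between the ketene carbon and the CMe2 terminus (second closure: the six-membered ring of 9, a net two-carbon ring expansion of the four-membered ring of 7). The closest known reaction type is the Danheiser benzannulation of cyclobutenones with ynol ethers, together with the thermal closure of dienylketenes to 6,6-dialkylcyclohexa-2,4-dienones; new here is that the hydrogen-free CMe2 terminus forbids the final tautomerization, so the cascade should stop at the non-aromatic dienone that already carries the quaternary carbon, the C-methyl group and the 1,3,5-oxygen pattern of the target ring. Aqueous acid then hydrolyses the vinylogous ester and the dienol ether of crude 9 in the same flask (protonation, addition of water, loss of ethanol) to the stable enol 10, acid being chosen because the 2,2-dimethyl-1,3-diketone unit would suffer retro-Claisen cleavage in hydroxide. No stereocenter results, since the one carbon stereocenter of 7 is racemic, transient and erased on ring opening. The regioselectivity of the [2+2] event, on which the oxygen pattern depends, is secured by the polarization of 5 (nucleophilic at the carbon remote from oxygen, which attacks the ketene carbonyl carbon), and the inward rotation of the alkenyl group needed for closure is secured by the reversibility of the ring opening of 7, because only the 3E ketene is drained by the irreversible 6π step. Capture of 6 has to outrun the 1,5-hydrogen shift from its Z-methyl group, which is why 6 is formed by light at 20 °C in an excess of 5, below the temperature at which ethyl ynol ethers lose ethene.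

**Step 3**
Reactants: 10 3,5-dihydroxy-4,6,6-trimethylcyclohexa-2,4-dien-1-one; 11 (2S)-2-methylbutanoic acid
Product: 14 3,5-dihydroxy-4,6,6-trimethyl-2-[(2S)-2-methylbutanoyl]cyclohexa-2,4-dien-1-one, via O-acylisourea 12 (not isolated), via enol ester 13 (not isolated)
Conditions: DCC (1.1 equiv), DMAP (1.2 equiv), CH2Cl2, 0 °C to rt
Reagents that add atoms: none
Why: Steglich-type O-acylation through the O-acylisourea should give enol ester 13, from which DMAP relays the acyl group to the only unsubstituted ring carbon (acyl-transfer rearrangement of enol esters to 2-acyl-1,3-diones, an anionic Fries-type shift), the hydrogen-bonded C-acyl triketone being the thermodynamic sink; the S center comes from 11 and should survive because no base stronger than DMAP is present.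

**Step 4**
Reactants: 14 3,5-dihydroxy-4,6,6-trimethyl-2-[(2S)-2-methylbutanoyl]cyclohexa-2,4-dien-1-one; 15 (−)-β-caryophyllene
Product: 17 target meroterpenoid, via o-quinone methide 16 (not isolated)
Conditions: Ag2O (2 equiv), TEMPO (0.2 equiv), PhMe, rt, terpene in threefold excess
Reagents that add atoms: none
Why: Dehydrogenation of the C-methyl vinylogous acid by Ag2O, with TEMPO as hydrogen-atom relay, should give o-quinone methide 16, which the strained trans-trisubstituted alkene of 15 traps in an inverse-electron-demand hetero-Diels–Alder reaction: the methylene carbon bonds to the alkene CH and the oxygen to the methyl-bearing carbon (Markovnikov sense), suprafacial addition to the E alkene gives the trans ring fusion, attack on the exposed face of the major βα conformer of 15 (the face peracids also attack) should set R at the C–O carbon and S at the CH carbon, the carbonyl next to the gem-dimethyl carbon is the one that closes because the other flanking oxygen is held as the hydrogen-bonded enol of the acyl group, and the less strained exocyclic methylene of 15 should stay untouched.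

**Compound list**

1 | isobutyryl chloride (2-methylpropanoyl chloride) | CC(C)C(=O)Cl | starting material
2 | ethoxyacetylene (ethoxyethyne) | CCOC#C | starting material
3 | dimethylketene | CC(C)=C=O | intermediate
4 | 3-ethoxy-4,4-dimethylcyclobut-2-en-1-one | CCOC1=CC(=O)C1(C)C | intermediate
5 | 1-ethoxyprop-1-yne | CCOC#CC | starting material
6 | 3-ethoxy-4-methylpenta-1,3-dien-1-one (vinylketene) | CCOC(C=C=O)=C(C)C | intermediate
7 | 3-ethoxy-4-(1-ethoxy-2-methylprop-1-en-1-yl)-2-methylcyclobut-2-en-1-one (racemic) | CCOC1=C(C)C(=O)C1C(OCC)=C(C)C | intermediate
8 | (3E)-3,5-diethoxy-2,6-dimethylhepta-1,3,5-trien-1-one (dienylketene) | O=C=C(C)/C(OCC)=C\C(OCC)=C(C)C | intermediate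
9 | 3,5-diethoxy-2,6,6-trimethylcyclohexa-2,4-dien-1-one | CCOC1=CC(OCC)=C(C)C(=O)C1(C)C | intermediate
10 | 3,5-dihydroxy-4,6,6-trimethylcyclohexa-2,4-dien-1-one (enol form of 2,2,4-trimethylcyclohexane-1,3,5-trione) | CC1=C(O)C(C)(C)C(=O)C=C1O | intermediate
11 | (2S)-2-methylbutanoic acid | CC[C@H](C)C(=O)O | starting material
12 | O-[(2S)-2-methylbutanoyl]-N,N'-dicyclohexylisourea | CC[C@H](C)C(=O)OC(=NC1CCCCC1)NC1CCCCC1 | intermediate
13 | 5-hydroxy-4,4,6-trimethyl-3-oxocyclohexa-1,5-dien-1-yl (2S)-2-methylbutanoate (one of the interconverting enol esters) | CC[C@H](C)C(=O)OC1=CC(=O)C(C)(C)C(O)=C1C | intermediate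
14 | 3,5-dihydroxy-4,6,6-trimethyl-2-[(2S)-2-methylbutanoyl]cyclohexa-2,4-dien-1-one | CC[C@H](C)C(=O)C1=C(O)C(C)=C(O)C(C)(C)C1=O | intermediate
15 | (−)-β-caryophyllene, (1R,4E,9S)-4,11,11-trimethyl-8-methylidenebicyclo[7.2.0]undec-4-ene | C=C1CC/C=C(\C)CC[C@@H]2[C@@H]1CC2(C)C | starting material
16 | 3-hydroxy-6,6-dimethyl-4-methylidene-2-[(2S)-2-methylbutanoyl]cyclohex-2-ene-1,5-dione (o-quinone methide) | C=C1C(=O)C(C)(C)C(=O)C(C(=O)[C@@H](C)CC)=C1O | intermediate
17 | target: trans-fused dihydropyran adduct of 15 and 16; C–O quaternary carbon R, adjacent ring-fusion CH S, cyclobutane ring-fusion carbons as in 15, side chain S | C=C1CC[C@H]2CC3=C(O[C@]2(C)CC[C@@H]2[C@@H]1CC2(C)C)C(C)(C)C(=O)C(C(=O)[C@@H](C)CC)=C3O | target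

**Totals**

Total step count: 4. Longest linear sequence: 4 steps (1 → 4 → 10 → 14 → 17).

**Steps most likely to fail**

Step 2. Capture of vinylketene 6 by the ynol ether may lose to its 1,5-hydrogen shift or to ketene dimerization, secondary photochemistry of the dienone may erode the material, and the hydrolysis stage may be accompanied by retro-Claisen ring cleavage. The fallback uses known chemistry, sets out from 11 and comes back at 14. Acid 11 is heated with commercial phloroglucinol (benzene-1,3,5-triol, Oc1cc(O)cc(O)c1) in BF3·OEt2 at 80 °C in a Friedel–Crafts acylation with the free acid, which should give 1-(2,4,6-trihydroxyphenyl)-(2S)-2-methylbutan-1-one F1. Dearomatizing C-methylation of F1 with NaOMe and MeI (three equivalents) in MeOH, twice at one ring carbon and once at the other, should then give 14. The ring is then taken from an arene, and compounds 4 to 10 as well as step 3 are bypassed.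

Step 4. Over-oxidation of the enol or of the allylic positions of 15 by the silver oxidant, self-condensation of the quinone methide, closure through the other carbonyl oxygen, and low facial selectivity between the βα and ββ conformers may all lower the return. The fallback removes the oxidant and brings the methylene carbon in from formaldehyde; it sets out from 11 and comes back at 16 and hence 17. Acylphloroglucinol F1, made as in the fallback for step 2, is C-methylated twice at one carbon (NaOMe, MeI two equivalents, MeOH) to 3,5-dihydroxy-6,6-dimethyl-2-[(2S)-2-methylbutanoyl]cyclohexa-2,4-dien-1-one F2. Heating F2 with paraformaldehyde (formaldehyde, C=O) and 15 (NaOAc, AcOH, 80 °C) should give, by Knoevenagel-type hydroxymethylation, 3,5-dihydroxy-4-(hydroxymethyl)-6,6-dimethyl-2-[(2S)-2-methylbutanoyl]cyclohexa-2,4-dien-1-one F3. F3 loses water to the same quinone methide 16, which 15 traps as in step 4; a methylene-bridged dimer of F2, should it form, is expected to re-enter through retro-Michael cleavage on heating. The diastereomer from the ββ conformer would in either variant be removed by chromatography.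

Step 3. The acyl group may stall on oxygen, may be delivered to the methyl-bearing carbon, or the α-center may epimerize through the acylpyridinium ion. The fallback replaces nucleophile-catalysed acyl transfer by direct electrophilic substitution at carbon; it sets out from 11 and 10 and comes back at 14. Acid 11 is converted with oxalyl chloride and catalytic DMF in CH2Cl2 into (2S)-2-methylbutanoyl chloride F4. F4 acylates the enol carbon of 10 under AlCl3 in PhNO2/CH2Cl2 at 0 °C (Friedel–Crafts C-acylation, the classical entry to acylated cyclohexanetrione enols), which should give 14 after aqueous work-up.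

**Further compounds**

F1 | step 2 | 1-(2,4,6-trihydroxyphenyl)-(2S)-2-methylbutan-1-one | CC[C@H](C)C(=O)c1c(O)cc(O)cc1O
F2 | step 4 | 3,5-dihydroxy-6,6-dimethyl-2-[(2S)-2-methylbutanoyl]cyclohexa-2,4-dien-1-one | CC[C@H](C)C(=O)C1=C(O)C=C(O)C(C)(C)C1=O
F3 | step 4 | 3,5-dihydroxy-4-(hydroxymethyl)-6,6-dimethyl-2-[(2S)-2-methylbutanoyl]cyclohexa-2,4-dien-1-one | CC[C@H](C)C(=O)C1=C(O)C(CO)=C(O)C(C)(C)C1=O
F4 | step 3 | (2S)-2-methylbutanoyl chloride | CC[C@H](C)C(=O)Cl
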